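The retrosynthesis adjusts the aryl ether C–O bond and the carboxyl oxidation level last. It cuts the methyl group on the sp2 ring carbon back to a ketone (via an enol triflate). It then cuts the ring bond between the CH2 next to that ketone (the later vinylic CH) and the CH that carries the isopropenyl group.
The enabling feature is that this CH is allylic through its isopropenyl group and lies 1,3 to the carbonyl carbon. The other five ring carbons can therefore be held in a δ-lactone/oxane ring whose oxygen occupies the place of the missing carbon.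
In the forward direction the order is: boron aldol, phosphonoacetate, temporary δ-lactone ring, conjugate methylation and hydroxymethylation on the lactone, methylenation (which brings in the missing carbon), O-to-C shift (opens the oxane, closes the cyclohexanone), triflate/methyl coupling, aryl ether, acid.
The aldol carbinol is set by reagent control and directs the methyl group trans; the methyl group directs the CH2OH trans. These two centres then fix the isopropenyl-bearing carbon when its C–O bond is exchanged for the C–C bond.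

Key step: step 8

Assumption: (−)-Ipc2BCl is taken as the antipode that gives the (R)-carbinol from a methyl ketone and methacrolein. If the sense is the opposite, the (+)-reagent is used.

Step 1
Reactants: 1 5-hydroxypentan-2-one
Product: 2 5-[(tert-butyldiphenylsilyl)oxy]pentan-2-one
Conditions: TBDPSCl, imidazole, DMF, 0 °C to rt
Reagents that add atoms: tert-butyl(chloro)diphenylsilane CC(C)(C)[Si](Cl)(c1ccccc1)c1ccccc1
Why: Imidazole-promoted silyl ether formation keeps the future carboxyl carbon at the alcohol level, because an ester would not survive the later titanium methylenation.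

Step 2
Reactants: 2 5-[(tert-butyldiphenylsilyl)oxy]pentan-2-one, 3 methacrolein
Product: 4 (3R)-8-[(tert-butyldiphenylsilyl)oxy]-3-hydroxy-2-methyloct-1-en-5-one
Conditions: (−)-Ipc2BCl, Et3N, Et2O, 0 °C; 3, −78 to −20 °C; H2O2, MeOH, pH 7 buffer
Reagents that add atoms: none
Why: In this Paterson boron aldol the reagent enolises the methyl side of 2 and the chiral boron enolate adds to one face of methacrolein, which sets the (R)-carbinol, the only centre that comes from a reagent.

Step 3
Reactants: 4 (3R)-8-[(tert-butyldiphenylsilyl)oxy]-3-hydroxy-2-methyloct-1-en-5-one, 5 (diethoxyphosphoryl)acetic acid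
Product: 6 (3R)-8-[(tert-butyldiphenylsilyl)oxy]-2-methyl-5-oxooct-1-en-3-yl (diethoxyphosphoryl)acetate
Conditions: DCC, DMAP (cat.), CH2Cl2, 0 °C to rt
Reagents that add atoms: none
Why: Steglich esterification acylates the secondary allylic alcohol under near-neutral conditions, so the β-hydroxy ketone should neither eliminate nor undergo retro-aldol cleavage, and the carbinol centre is untouched.

Step 4
Reactants: 6 (3R)-8-[(tert-butyldiphenylsilyl)oxy]-2-methyl-5-oxooct-1-en-3-yl (diethoxyphosphoryl)acetate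
Product: 7 (6R)-4-{3-[(tert-butyldiphenylsilyl)oxy]propyl}-6-(prop-1-en-2-yl)-5,6-dihydro-2H-pyran-2-one
Conditions: LiCl, DBU, MeCN, rt
Reagents that add atoms: none
Why: This intramolecular Horner–Wadsworth–Emmons olefination (Masamune–Roush conditions) should outrun β-elimination of the acyloxy group because the phosphonate CH2 is far more acidic than the ketone α-CH2, and the six-membered ring enforces the cis alkene.

Step 5
Reactants: 7 (6R)-4-{3-[(tert-butyldiphenylsilyl)oxy]propyl}-6-(prop-1-en-2-yl)-5,6-dihydro-2H-pyran-2-one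
Product: 9 (3S,4R,6R)-4-{3-[(tert-butyldiphenylsilyl)oxy]propyl}-3-(hydroxymethyl)-4-methyl-6-(prop-1-en-2-yl)oxan-2-one, via trimethylsilyl ketene acetal 8 (not isolated)
Conditions: MeMgBr, CuBr·SMe2 (10 mol %), TMSCl, HMPA, THF, −78 °C; then MeLi, THF, 0 °C; CH2O (gas), −78 °C
Reagents that add atoms: methylmagnesium bromide C[Mg]Br; chlorotrimethylsilane C[Si](C)(C)Cl; formaldehyde C=O
Why: In this copper-catalysed, TMSCl-accelerated conjugate addition with aldol trapping of the regiodefined enolate, the methyl group enters axially anti to the pseudo-equatorial isopropenyl group (trans-4,6 rule) and formaldehyde then enters anti to the new axial methyl, which sets the quaternary centre and its neighbour, while the low temperature is meant to keep SN2′ opening of the allylic lactone out.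

Step 6
Reactants: 9 (3S,4R,6R)-4-{3-[(tert-butyldiphenylsilyl)oxy]propyl}-3-(hydroxymethyl)-4-methyl-6-(prop-1-en-2-yl)oxan-2-one
Product: 10 (3S,4R,6R)-4-{3-[(tert-butyldiphenylsilyl)oxy]propyl}-4-methyl-6-(prop-1-en-2-yl)-3-{[(triethylsilyl)oxy]methyl}oxan-2-one
Conditions: TESCl, imidazole, CH2Cl2, 0 °C
Reagents that add atoms: chlorotriethylsilane CC[Si](Cl)(CC)CC
Why: Mild silylation blocks retro-aldol loss of formaldehyde and gives a silyl ether that can later be removed in the presence of the TBDPS ether.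

Step 7
Reactants: 10 (3S,4R,6R)-4-{3-[(tert-butyldiphenylsilyl)oxy]propyl}-4-methyl-6-(prop-1-en-2-yl)-3-{[(triethylsilyl)oxy]methyl}oxan-2-one
Product: 11 (3S,4R,6R)-4-{3-[(tert-butyldiphenylsilyl)oxy]propyl}-4-methyl-2-methylidene-6-(prop-1-en-2-yl)-3-{[(triethylsilyl)oxy]methyl}oxane
Conditions: Cp2TiMe2, toluene, 75 °C, dark
Reagents that add atoms: dimethyltitanocene [CH3-].[CH3-].[Ti+4].c1cc[cH-]c1.c1cc[cH-]c1
Why: Petasis methylenation turns the lactone C=O into the exocyclic enol ether under non-basic conditions, so the α-centre is not epimerised, and it brings in the carbon that becomes the vinylic ring CH.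

Step 8
Reactants: 11 (3S,4R,6R)-4-{3-[(tert-butyldiphenylsilyl)oxy]propyl}-4-methyl-2-methylidene-6-(prop-1-en-2-yl)-3-{[(triethylsilyl)oxy]methyl}oxane
Product: 12 (2S,3R,5S)-3-{3-[(tert-butyldiphenylsilyl)oxy]propyl}-3-methyl-5-(prop-1-en-2-yl)-2-{[(triethylsilyl)oxy]methyl}cyclohexan-1-one
Conditions: TMSOTf (15 mol %), 2,6-di-tert-butyl-4-methylpyridine (30 mol %), CH2Cl2, −78 to −40 °C
Reagents that add atoms: none
Why: Proposed new method: TMSOTf should silylate the ring oxygen of 11 and ionise its allylic C–O bond, which gives a 1-alkyl-2-methylallyl cation tied through four carbons to the trimethylsilyl enol ether of a methyl ketone; the enol-ether CH2 attacks the substituted allyl terminus and the silyl cation passes on to the next molecule of 11. The closest known reaction types are the Petasis–Ferrier rearrangement, the Ferrier-type O-to-C carbocyclisation of 2-methyleneoxanes and the Lewis-acid [1,3] shift of allyl vinyl ethers; new is a plain allyl cation as the electrophile in the ring-to-ring version. The cyclohexanone closes in the 6-(enolendo)-exo-trig mode, whereas attack at the CH2 terminus would need an eight-membered ring. The new stereocentre is controlled by the two centres made on the lactone: A(1,2) strain against the OSiMe3 group holds the CH2OTES group axial, this puts the ring methyl axial on the opposite face, and the isopropenyl unit must then sit equatorial, which is also the result of ion-pair collapse with retention. The step needs [1,3] over [3,3] selectivity and C- over O-capture: the Claisen path to a cyclooctenone requires the isopropenyl group axial and syn-diaxial to the propyl chain, the silyl ether oxygens are shielded by their silicon groups, and the hindered pyridine removes triflic acid that would move the exocyclic double bond into the ring or cause proton loss.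

Step 9
Reactants: 12 (2S,3R,5S)-3-{3-[(tert-butyldiphenylsilyl)oxy]propyl}-3-methyl-5-(prop-1-en-2-yl)-2-{[(triethylsilyl)oxy]methyl}cyclohexan-1-one
Product: 13 (3S,5R,6S)-5-{3-[(tert-butyldiphenylsilyl)oxy]propyl}-5-methyl-3-(prop-1-en-2-yl)-6-{[(triethylsilyl)oxy]methyl}cyclohex-1-en-1-yl trifluoromethanesulfonate
Conditions: KHMDS, THF, −78 °C; Comins' reagent, −78 °C
Reagents that add atoms: N-(5-chloropyridin-2-yl)bis(trifluoromethanesulfonimide) O=S(=O)(N(c1ccc(Cl)cn1)S(=O)(=O)C(F)(F)F)C(F)(F)F
Why: Kinetic deprotonation takes the unhindered ring CH2 rather than the hindered α-CH (whose enolate could expel silyloxide), and O-triflation fixes the double bond between the future vinylic CH and the future methyl-bearing carbon.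

Step 10
Reactants: 13 (3S,5R,6S)-5-{3-[(tert-butyldiphenylsilyl)oxy]propyl}-5-methyl-3-(prop-1-en-2-yl)-6-{[(triethylsilyl)oxy]methyl}cyclohex-1-en-1-yl trifluoromethanesulfonate
Product: 14 tert-butyl(3-{(1R,2R,5S)-1,3-dimethyl-5-(prop-1-en-2-yl)-2-{[(triethylsilyl)oxy]methyl}cyclohex-3-en-1-yl}propoxy)diphenylsilane
Conditions: MeMgBr, Fe(acac)3 (5 mol %), THF/NMP, −30 °C
Reagents that add atoms: methylmagnesium bromide C[Mg]Br
Why: Iron-catalysed Kumada-type coupling of an alkenyl triflate replaces OTf by methyl with the double bond held in place and touches no stereocentre.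

Step 11
Reactants: 14 tert-butyl(3-{(1R,2R,5S)-1,3-dimethyl-5-(prop-1-en-2-yl)-2-{[(triethylsilyl)oxy]methyl}cyclohex-3-en-1-yl}propoxy)diphenylsilane
Product: 15 {(1R,4S,6R)-6-{3-[(tert-butyldiphenylsilyl)oxy]propyl}-2,6-dimethyl-4-(prop-1-en-2-yl)cyclohex-2-en-1-yl}methanol
Conditions: PPTS (cat.), MeOH/CH2Cl2, 0 °C
Reagents that add atoms: none
Why: Acid-catalysed methanolysis cleaves a triethylsilyl ether far faster than a tert-butyldiphenylsilyl ether and is too mild to protonate the two alkenes.

Step 12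
Reactants: 15 {(1R,4S,6R)-6-{3-[(tert-butyldiphenylsilyl)oxy]propyl}-2,6-dimethyl-4-(prop-1-en-2-yl)cyclohex-2-en-1-yl}methanol, 16 umbelliferone (7-hydroxy-2H-chromen-2-one)
Product: 17 7-({(1R,4S,6R)-6-{3-[(tert-butyldiphenylsilyl)oxy]propyl}-2,6-dimethyl-4-(prop-1-en-2-yl)cyclohex-2-en-1-yl}methoxy)-2H-chromen-2-one
Conditions: PPh3, DIAD, toluene, 0 to 60 °C
Reagents that add atoms: none
Why: Mitsunobu etherification joins the acidic phenol to the primary carbinol carbon without base that could harm the coumarin and without touching a stereocentre.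

Step 13
Reactants: 17 7-({(1R,4S,6R)-6-{3-[(tert-butyldiphenylsilyl)oxy]propyl}-2,6-dimethyl-4-(prop-1-en-2-yl)cyclohex-2-en-1-yl}methoxy)-2H-chromen-2-one
Product: 18 7-{[(1R,4S,6R)-6-(3-hydroxypropyl)-2,6-dimethyl-4-(prop-1-en-2-yl)cyclohex-2-en-1-yl]methoxy}-2H-chromen-2-one
Conditions: TBAF, THF, 0 °C to rt
Reagents that add atoms: none
Why: Fluoride desilylation frees the chain alcohol, and the aryl ether, the coumarin and both alkenes are inert to it.

Step 14
Reactants: 18 7-{[(1R,4S,6R)-6-(3-hydroxypropyl)-2,6-dimethyl-4-(prop-1-en-2-yl)cyclohex-2-en-1-yl]methoxy}-2H-chromen-2-one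
Product: 19 3-[(1R,2R,5S)-1,3-dimethyl-2-{[(2-oxo-2H-chromen-7-yl)oxy]methyl}-5-(prop-1-en-2-yl)cyclohex-3-en-1-yl]propanoic acid
Conditions: TEMPO (cat.), PhI(OAc)2, MeCN/H2O, rt
Reagents that add atoms: water O
Why: The oxoammonium (TEMPO/PhI(OAc)2) oxidation takes the primary alcohol through the aldehyde hydrate to the acid and leaves isolated alkenes and the coumarin alone.

Compound list
1 | 5-hydroxypentan-2-one | CC(=O)CCCO | starting material
2 | 5-[(tert-butyldiphenylsilyl)oxy]pentan-2-one | CC(=O)CCCO[Si](c1ccccc1)(c1ccccc1)C(C)(C)C | intermediate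
3 | methacrolein | C=C(C)C=O | starting material
4 | (3R)-8-[(tert-butyldiphenylsilyl)oxy]-3-hydroxy-2-methyloct-1-en-5-one | C=C(C)[C@@H](CC(=O)CCCO[Si](c1ccccc1)(c1ccccc1)C(C)(C)C)O | intermediate
5 | (diethoxyphosphoryl)acetic acid | CCOP(=O)(CC(=O)O)OCC | starting material
6 | (3R)-8-[(tert-butyldiphenylsilyl)oxy]-2-methyl-5-oxooct-1-en-3-yl (diethoxyphosphoryl)acetate | C=C(C)[C@@H](CC(=O)CCCO[Si](c1ccccc1)(c1ccccc1)C(C)(C)C)OC(=O)CP(=O)(OCC)OCC | intermediate
7 | (6R)-4-{3-[(tert-butyldiphenylsilyl)oxy]propyl}-6-(prop-1-en-2-yl)-5,6-dihydro-2H-pyran-2-one | C=C(C)[C@@H]1OC(=O)C=C(CCCO[Si](c2ccccc2)(c2ccccc2)C(C)(C)C)C1 | intermediate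
8 | trimethylsilyl ketene acetal, (2R,4R)-4-{3-[(tert-butyldiphenylsilyl)oxy]propyl}-4-methyl-2-(prop-1-en-2-yl)-6-[(trimethylsilyl)oxy]-3,4-dihydro-2H-pyran | C=C(C)[C@@H]1OC(O[Si](C)(C)C)=C[C@](C)(CCCO[Si](c2ccccc2)(c2ccccc2)C(C)(C)C)C1 | intermediate
9 | (3S,4R,6R)-4-{3-[(tert-butyldiphenylsilyl)oxy]propyl}-3-(hydroxymethyl)-4-methyl-6-(prop-1-en-2-yl)oxan-2-one | C=C(C)[C@@H]1OC(=O)[C@H](CO)[C@](C)(CCCO[Si](c2ccccc2)(c2ccccc2)C(C)(C)C)C1 | intermediate
10 | (3S,4R,6R)-4-{3-[(tert-butyldiphenylsilyl)oxy]propyl}-4-methyl-6-(prop-1-en-2-yl)-3-{[(triethylsilyl)oxy]methyl}oxan-2-one | C=C(C)[C@@H]1OC(=O)[C@H](CO[Si](CC)(CC)CC)[C@](C)(CCCO[Si](c2ccccc2)(c2ccccc2)C(C)(C)C)C1 | intermediate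
11 | (3S,4R,6R)-4-{3-[(tert-butyldiphenylsilyl)oxy]propyl}-4-methyl-2-methylidene-6-(prop-1-en-2-yl)-3-{[(triethylsilyl)oxy]methyl}oxane | C=C(C)[C@@H]1OC(=C)[C@H](CO[Si](CC)(CC)CC)[C@](C)(CCCO[Si](c2ccccc2)(c2ccccc2)C(C)(C)C)C1 | intermediate
12 | (2S,3R,5S)-3-{3-[(tert-butyldiphenylsilyl)oxy]propyl}-3-methyl-5-(prop-1-en-2-yl)-2-{[(triethylsilyl)oxy]methyl}cyclohexan-1-one | C=C(C)[C@@H]1CC(=O)[C@H](CO[Si](CC)(CC)CC)[C@](C)(CCCO[Si](c2ccccc2)(c2ccccc2)C(C)(C)C)C1 | intermediate
13 | (3S,5R,6S)-5-{3-[(tert-butyldiphenylsilyl)oxy]propyl}-5-methyl-3-(prop-1-en-2-yl)-6-{[(triethylsilyl)oxy]methyl}cyclohex-1-en-1-yl trifluoromethanesulfonate | C=C(C)[C@@H]1C=C(OS(=O)(=O)C(F)(F)F)[C@H](CO[Si](CC)(CC)CC)[C@](C)(CCCO[Si](c2ccccc2)(c2ccccc2)C(C)(C)C)C1 | intermediate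
14 | tert-butyl(3-{(1R,2R,5S)-1,3-dimethyl-5-(prop-1-en-2-yl)-2-{[(triethylsilyl)oxy]methyl}cyclohex-3-en-1-yl}propoxy)diphenylsilane | C=C(C)[C@@H]1C=C(C)[C@H](CO[Si](CC)(CC)CC)[C@](C)(CCCO[Si](c2ccccc2)(c2ccccc2)C(C)(C)C)C1 | intermediate
15 | {(1R,4S,6R)-6-{3-[(tert-butyldiphenylsilyl)oxy]propyl}-2,6-dimethyl-4-(prop-1-en-2-yl)cyclohex-2-en-1-yl}methanol | C=C(C)[C@@H]1C=C(C)[C@H](CO)[C@](C)(CCCO[Si](c2ccccc2)(c2ccccc2)C(C)(C)C)C1 | intermediate
16 | umbelliferone (7-hydroxy-2H-chromen-2-one) | Oc1ccc2ccc(=O)oc2c1 | starting material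
17 | 7-({(1R,4S,6R)-6-{3-[(tert-butyldiphenylsilyl)oxy]propyl}-2,6-dimethyl-4-(prop-1-en-2-yl)cyclohex-2-en-1-yl}methoxy)-2H-chromen-2-one | C=C(C)[C@@H]1C=C(C)[C@H](COc2ccc3ccc(=O)oc3c2)[C@](C)(CCCO[Si](c2ccccc2)(c2ccccc2)C(C)(C)C)C1 | intermediate
18 | 7-{[(1R,4S,6R)-6-(3-hydroxypropyl)-2,6-dimethyl-4-(prop-1-en-2-yl)cyclohex-2-en-1-yl]methoxy}-2H-chromen-2-one | C=C(C)[C@@H]1C=C(C)[C@H](COc2ccc3ccc(=O)oc3c2)[C@](C)(CCCO)C1 | intermediate
19 | 3-[(1R,2R,5S)-1,3-dimethyl-2-{[(2-oxo-2H-chromen-7-yl)oxy]methyl}-5-(prop-1-en-2-yl)cyclohex-3-en-1-yl]propanoic acid | C=C(C)[C@@H]1C=C(C)[C@H](COc2ccc3ccc(=O)oc3c2)[C@](C)(CCC(=O)O)C1 | target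

Total step count: 14. Longest linear sequence: 14.

Steps most likely to fail

Step 8. After ionisation the allyl cation may lose a proton to give a diene, be captured by a silyl ether oxygen, or the substrate may take the [3,3] path instead of C–C closure at the substituted terminus. The fallback uses known chemistry and sets out from 11. Hydrolysis on wet silica gel with oxalic acid gives the δ-hydroxy methyl ketone F1. Methyl chloroformate and pyridine convert its allylic alcohol into the methyl carbonate F2. F2 is then closed with Pd(PPh3)4 and pyrrolidine, an intramolecular Tsuji–Trost allylation of the methyl-side enamine by the π-allyl complex of divalent palladium that forms from zerovalent palladium. Face exchange of the allyl complex and the same axial CH2OTES / axial methyl bias should lead back to 12.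

Step 5. The organocopper species may open the allylic lactone by SN2′ attack at the isopropenyl CH2, the addition to the β,β-disubstituted lactone may stall, or formaldehyde may be lost again by retro-aldol cleavage. The fallback masks the alkene so that no allylic C–O bond is present during the copper step, and it sets out from 2. Isobutyraldehyde and PhSeCl give 2-methyl-2-(phenylselanyl)propanal F3. The same boron aldol with 2 gives the carbinol F4, esterification with 5 gives F5, and the intramolecular olefination gives the lactone F6. Copper-catalysed methylation gives the silyl ketene acetal F7, and fluoride-triggered (Bu4N Ph3SiF2) hydroxymethylation gives F8. Oxidation with H2O2 and selenoxide syn-elimination away from the oxygen-bearing carbon unveils the isopropenyl group and rejoins the route at 9.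

Step 2. Enantioface discrimination by the boron enolate of a methyl ketone may be insufficient for a single enantiomer. The fallback sets out from 2 and 3. A racemic lithium aldol (LDA, THF, −78 °C) gives the racemic carbinol F9. A Sharpless kinetic resolution (Ti(OiPr)4, L-(+)-diisopropyl tartrate, t-BuOOH, 4 Å sieves, CH2Cl2, −20 °C) then consumes the (S)-carbinol by epoxidation and leaves the (R)-carbinol, which is 4.

Further compounds
F1 | step 8 | (3S,4R,6R)-4-{3-[(tert-butyldiphenylsilyl)oxy]propyl}-6-hydroxy-4,7-dimethyl-3-{[(triethylsilyl)oxy]methyl}oct-7-en-2-one | C=C(C)[C@H](O)C[C@@](C)(CCCO[Si](c1ccccc1)(c1ccccc1)C(C)(C)C)[C@@H](CO[Si](CC)(CC)CC)C(C)=O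
F2 | step 8 | methyl carbonate of F1 at the allylic hydroxyl group | C=C(C)[C@H](OC(=O)OC)C[C@@](C)(CCCO[Si](c1ccccc1)(c1ccccc1)C(C)(C)C)[C@@H](CO[Si](CC)(CC)CC)C(C)=O
F3 | step 5 | 2-methyl-2-(phenylselanyl)propanal | CC(C)([Se]c1ccccc1)C=O
F4 | step 5 | (6R)-1-[(tert-butyldiphenylsilyl)oxy]-6-hydroxy-7-methyl-7-(phenylselanyl)octan-4-one | CC(C)([Se]c1ccccc1)[C@@H](CC(=O)CCCO[Si](c1ccccc1)(c1ccccc1)C(C)(C)C)O
F5 | step 5 | (diethoxyphosphoryl)acetate of F4 | CC(C)([Se]c1ccccc1)[C@@H](CC(=O)CCCO[Si](c1ccccc1)(c1ccccc1)C(C)(C)C)OC(=O)CP(=O)(OCC)OCC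
F6 | step 5 | (6R)-4-{3-[(tert-butyldiphenylsilyl)oxy]propyl}-6-[2-(phenylselanyl)propan-2-yl]-5,6-dihydro-2H-pyran-2-one | CC(C)([Se]c2ccccc2)[C@@H]1OC(=O)C=C(CCCO[Si](c2ccccc2)(c2ccccc2)C(C)(C)C)C1
F7 | step 5 | trimethylsilyl ketene acetal from methyl addition to F6 | CC(C)([Se]c2ccccc2)[C@@H]1OC(O[Si](C)(C)C)=C[C@](C)(CCCO[Si](c2ccccc2)(c2ccccc2)C(C)(C)C)C1
F8 | step 5 | (3S,4R,6R)-4-{3-[(tert-butyldiphenylsilyl)oxy]propyl}-3-(hydroxymethyl)-4-methyl-6-[2-(phenylselanyl)propan-2-yl]oxan-2-one | CC(C)([Se]c2ccccc2)[C@@H]1OC(=O)[C@H](CO)[C@](C)(CCCO[Si](c2ccccc2)(c2ccccc2)C(C)(C)C)C1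
F9 | step 2 | racemic 8-[(tert-butyldiphenylsilyl)oxy]-3-hydroxy-2-methyloct-1-en-5-one | C=C(C)C(O)CC(=O)CCCO[Si](c1ccccc1)(c1ccccc1)C(C)(C)C
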